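Watch G.

| setting | gamma | delta | ochre | teal | grey |
|---|---|---|---|---|---|
| E | 2.8 M | 2.8 M | 2.0 M | 2.0 M | 2.0 M |
| temperature | −10 °C | 12 °C | −20 °C | 0 °C | 20 °C |
| remark | run made earlier | run made earlier |  |  |  |
| time |  |  | 50 min | 50 min | 50 min |

| run | time / min | G / % | Z / % | D / % | E / % |
|---|---|---|---|---|---|
| gamma | 2.50 | 8.0 | 2.1 | 11.7 | 80.2 |
| gamma | 6.00 | 10.5 | 3.0 | 33.7 | 55.2 |
| gamma | 12.0 | 10.7 | 2.2 | 60.6 | 27.8 |
| gamma | 20.0 | 11.8 | 2.6 | 75.3 | 11.1 |
| gamma | 25.0 | 10.9 | 2.3 | 82.6 | 8.0 |
| delta | 0.833 | 27.3 | 2.7 | 53.5 | 15.4 |
| delta | 2.00 | 29.0 | 0 | 69.1 | 2.5 |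
| delta | 4.00 | 31.1 | 0 | 70.6 | 0 |
| delta | 6.00 | 28.9 | 0 | 69.9 | 0 |
| delta | 8.00 | 29.4 | 1.6 | 71.6 | 0 |

(each reading ± 1 percentage point)

- percent here means E units held: one Z or D counts as two
- on the list of suspects stand: E + G -> D; E -> G; 2 E <-> Z

- which of these there is most of at the end, counted by the E in it, ochre (E / G / Z / D)
- which of these there is most of at the end, counted by the E in it, teal (E / G / Z / D)
- which of these there is most of at the end, counted by the E in it, grey (E / G / Z / D)
- final amount of the leader among these, as a percentage of the E charged, in ochre
- final amount of the leader among these, as a percentage of the E charged, in teal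
- final amount of the leader among these, as a percentage of the E charged, in grey

Step 1. On the list of suspects, two steps act on G. E makes G at a rate proportional to E, and E takes G into D at a rate proportional to E and to G. As E stands in both, you compare them through G. When they are equal, G stands still while E falls: a steady state. Call that share of the charge the ceiling. In gamma, G stays flat within the scatter over the last three readings, so their mean is my reading of the ceiling at gamma's charge and temperature: 11.1%.

Step 2. In delta, E reads 0% from 4.00 min on, and the mean of G over the next readings is 29.8%, so this end share need not be the ceiling. I leave Z aside here, as it reads 2.7% at most in delta. Each E making G adds one G, and each E going to D removes one. Following E to its end ties the two shares together: the gap left below the ceiling, as a part of the ceiling, is exp of minus (one plus the end share) over 2 ceilings. By trial, my reading of delta's ceiling comes out at 35.5%, above that end share.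

Step 3. The ceiling rises by the ratio of the charges, 1.40, when the charge drops to 2.0 M. I take each degree to multiply it by the same factor, which gives 9.20% for ochre, 26.4% for teal and 75.7% for grey.

Step 4. As a fractional rate, E reads 0.0958 /min in gamma, between its last three readings' first and last, and 2.25 /min in delta, from the start to its first reading. Taking each degree to multiply this rate by the same factor, and the charge to leave it unchanged, I reckon teal's E time at 2.49 min, far shorter than 50 min, and grey's at 0.141 min, shorter than teal's, so I expect both to finish. I reckon that ochre keeps 31.9% as E at 50 min.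

Step 5. My ends: teal has G 23.9% and D 76.1%, more than its G. Grey has G 47.0% and D 53.0%, more than its G. Ochre, with G at its ceiling and Z taken as gamma's last 2.3%, has D 56.6%, more than its E or G.

The forecast, reasoning that “G plateaus while E falls”, names D, D and D at 56%, 76% and 54% for ochre, teal and grey, close to my figures but not equal to them.

The flasks give D at 56.9% in ochre, D at 75.7% in teal and D at 53.9% in grey.

    E + G → D (k = 0.0700 /M/min, Ea = 55.0 kJ/mol)
    E → G (k = 0.0120 /min, Ea = 88.0 kJ/mol)
    2 E ⇌ Z (K = 0.0890 /M, k = 3.40 × 10⁻⁴ /M/min, Ea = 66.0 kJ/mol, ΔH = −25.0 kJ/mol)
    (constants at −20 °C)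

Now take a flask like teal but kept at 15 °C. The ceiling from gamma and delta comes to 58.2%, and the tie from step 2 then gives an end share of G of 40.8%. That flask ends with E at 0%, G at 40.6% and D at 59.4%.

The readings come from a simulation for substances that don't exist; scatter was added.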